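How much target stands after 6.0 h as the partner charge climbs from 1.00 equiv to 8.00 equiv, with reagent and protic impurity unchanged?

common to all: starting material 20 mM

|  | partner | reagent | protic impurity | remark | time |
|---|---|---|---|---|---|
| dawn | 1.4 equiv | 3 equiv | 6 mM | run made earlier |  |
| midnight | 11 equiv | 3 equiv | 6 mM | run made earlier |  |
| south-east | 1.00 equiv | 3.00 equiv | 6.00 mM |  | 6.0 h |
| north | 2.00 equiv | 3.00 equiv | 6.00 mM |  | 6.0 h |
| south-west | 4.00 equiv | 3.00 equiv | 6.00 mM |  | 6.0 h |
| south | 8.00 equiv | 3.00 equiv | 6.00 mM |  | 6.0 h |

| run | time / h | target / % | starting material / % |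
|---|---|---|---|
| dawn | 0.333 | 0.9 | 89.4 |
| dawn | 1.00 | 13.8 | 73.3 |
| dawn | 1.50 | 22.8 | 64.4 |
| dawn | 2.50 | 36.1 | 51.8 |
| dawn | 4.00 | 52.1 | 37.5 |
| dawn | 5.00 | 60.2 | 31.5 |
| dawn | 6.00 | 64.5 | 26.3 |
| midnight | 0.500 | 11.5 | 86.6 |
| midnight | 0.667 | 14.1 | 84.5 |
| midnight | 1.00 | 19.8 | 80.3 |
| midnight | 1.50 | 24.4 | 73.5 |
| midnight | 2.50 | 30.1 | 68.3 |
| midnight | 4.00 | 30.4 | 64.8 |
| midnight | 6.00 | 32.0 | 58.6 |

(scatter of a reading: 1 percentage point)

- [target] at the end for south-east, north, south-west, south, in this order
- how that number moves from the first to the last of them (hardly changes / rises, then falls / falls all the way / falls, then rises / rises all the way)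

- "hardly changes" means that all values lie within two and a half points (for a concentration: within two and a half percent of the largest)

Start with the two earlier runs. At the end, the dawn run holds 64.5% of target and the midnight run 32.0%, so target falls somewhere between those two partner charges. In the midnight run, starting material first disappears with a first-order rate constant of 0.288 h⁻¹, but over the last interval with 0.0503 h⁻¹. I read this as partner destroying reagent, pseudo-first-order in that large excess.

Now divide the fractional loss of starting material by the loss of reagent, and time drops out: per reagent spent, the logarithm of charged over remaining starting material varies inversely with partner. The midnight run gives 5.88 equiv. This product, partner equivalents times that logarithm once reagent is spent, I call the reach; it should carry over at this reagent charge.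

For the south flask, the reach leaves 48.0% of the starting material. But that flask has less partner and spends reagent more slowly. Scaling the midnight decay, I reckon 90.5% of the reagent gone by the end, so I expect 51.4% of the starting material to remain. A further doubt pulls the other way: the midnight run had not quite finished, and I leave that unreckoned. Nor does all lost starting material appear as target. The midnight run shows a fraction of 77.3%, so I expect 37.5% of the charge, or 7.51 mM. For the low-partner flasks, the reach gives me nothing.

The forecast gives 11.5 mM, 13 mM, 11.5 mM and 8.5 mM, a row that rises, then falls, with “reagent loss begins to bite” at 4.00 equiv. Its last value stands above mine.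

The simulation gives 9.06 mM, 13.9 mM, 11.8 mM and 8.25 mM, a row that rises, then falls.

    reagent + partner → second intermediate (k = 3.80 M⁻¹ h⁻¹)
    partner + protic impurity → quenched reagent (k = 110 M⁻¹ h⁻¹)
    starting material + second intermediate → side product (k = 0.600 M⁻¹ h⁻¹)
    starting material + reagent → open intermediate (k = 5.40 M⁻¹ h⁻¹)
    open intermediate + second intermediate → target (k = 880 M⁻¹ h⁻¹)

In the south flask, the shrinking supply of reagent is the largest single effect on the target: with that supply held at the charge, target reaches 16.4 mM instead of 8.25 mM. Its reach comes to 5.22 equiv, with 4.53% of the reagent charge left and 39.5 mM of second intermediate standing. The south-west flask reckons lower, at 3.87 equiv, with 21.8% of its reagent charge still there.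

(All runs are calculated on assumed constants; scatter was added.)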